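**Plan**

1. Numbering used: γ-lactam N4–C9a(=O)–C1–C2–C3; N4–C5…C8–C9(=O)–C10(Et)–C11(O)–C12–C1 completes the 11-membered ring; ring lactone C11–O–C14(=O)–C13(Me)–C12; pendant lactone C18(O)–C19–C20(Me)–C21(=O) on C3.
2. Retrosynthesis: pendant lactone ⇒ dibenzyl 1,4-diol (mask); C7–C8 ⇒ ring-closing metathesis, then H2; C10–C11 and O–C14 ⇒ syn aldol of a hex-1-en-3-one boron enolate and lactonisation; C1–C12 and C13–CH3 ⇒ Michael addition of the lactam enolate to a 5-menthyloxybutenolide with methylation; last, the pyrrolidinone is cut at C1–C2 and N4–C3.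
3. Enabling feature: N4–C9a(=O)–C1H2 of the γ-lactam is an N-alkylacetamide N,C-dianion in disguise, and C2–C3 is the terminal diol of a D-glyceraldehyde-derived anti-triol (N at C3 is syn to O at C18, so C3 has to be entered with inversion). Its 1,2-cyclic sulfate is a 1,2-bis-electrophile that can take both ring bonds in one flask.
4. Forward order: mannitol diacetonide → cyclic sulfate 12; dianion of N-butenylacetamide + 12 → pyrrolidinone 17; Michael/methylation (C12–C14); aldol/lactonisation (C9–C11, ring lactone); RCM (11-membered ring); hydrogenation/debenzylation; oxidative lactonisation (pendant lactone).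
5. Stereochemistry: C3 and C18 from D-glyceraldehyde (Felkin–Anh allylation, SN2 inversion at C3); C20 by cis-hydrogenation of an α-methylene lactone; C1 trans to C3 by enolate facial bias; C12 and C13 relayed from the (5S)-menthyloxy acetal; C10 and C11 by the Ipc2B (Z)-enolate.

Key step: step 9

Assumption (remark on the chemistry): the target SMILES is read as 1S,3S,10S,11R,12S,13S,18S,20S (pendant lactone 18,20-cis; pyrrolidinone 1,3-trans; ring lactone 11,12-cis and 12,13-trans; C10/C11 syn); (5S)-5-(d-menthyloxy)furan-2(5H)-one and hex-1-en-3-one are taken as purchasable, and (−)-Ipc2BOTf as a stock reagent made from (+)-α-pinene-derived Ipc2BH and TfOH.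

**Route**

Step 1
Reactants: 1 1,2:5,6-di-O-isopropylidene-D-mannitol
Product: 2 (R)-2,2-dimethyl-1,3-dioxolane-4-carbaldehyde
Conditions: NaIO4, sat. aq. NaHCO3, CH2Cl2, rt; used fresh
Reagents that add atoms: none
Why: Glycol cleavage (Malaprade reaction) of the only free 1,2-diol should give two molecules of the aldehyde, whose stereocentre (the future C3, still carrying oxygen) comes unchanged from D-mannitol.

Step 2
Reactants: 2 (R)-2,2-dimethyl-1,3-dioxolane-4-carbaldehyde; 3 ethyl 2-(bromomethyl)prop-2-enoate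
Product: 6 (5S)-5-[(4R)-2,2-dimethyl-1,3-dioxolan-4-yl]-3-methylideneoxolan-2-one, via allylzinc bromide 4 (not isolated), via zinc alkoxide of hydroxy ester 5 (not isolated)
Conditions: activated Zn dust, THF, 50 °C; sat. aq. NH4Cl work-up
Reagents that add atoms: none
Why: Dreiding–Schmidt reaction (Zn-mediated Barbier-type allylation with in-flask lactonisation of the zinc alkoxide), in which Felkin–Anh addition anti to the dioxolane C–O bond should set C18 (S) and so the anti relationship between the C18 and C3 oxygens.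

Step 3
Reactants: 6 (5S)-5-[(4R)-2,2-dimethyl-1,3-dioxolan-4-yl]-3-methylideneoxolan-2-one
Product: 7 (3S,5S)-5-[(4R)-2,2-dimethyl-1,3-dioxolan-4-yl]-3-methyloxolan-2-one
Conditions: H2 (1 atm), 10% Pd/C, EtOAc, rt
Reagents that add atoms: none
Why: Heterogeneous hydrogenation of the exocyclic methylene should deliver hydrogen to the lactone face opposite the C18 dioxolanyl group, giving the 3,5-cis lactone and thereby C20 (S).

Step 4
Reactants: 7 (3S,5S)-5-[(4R)-2,2-dimethyl-1,3-dioxolan-4-yl]-3-methyloxolan-2-one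
Product: 8 (2S,4S)-4-[(4R)-2,2-dimethyl-1,3-dioxolan-4-yl]-2-methylbutane-1,4-diol
Conditions: LiAlH4, THF, 0 °C to rt; Fieser work-up
Reagents that add atoms: none
Why: Hydride reduction of the lactone to the 1,4-diol is routine and turns the base-sensitive lactone with its epimerisable C20 into a form that survives the later organolithium and enolate steps.

Step 5
Reactants: 8 (2S,4S)-4-[(4R)-2,2-dimethyl-1,3-dioxolan-4-yl]-2-methylbutane-1,4-diol
Product: 9 (4R)-4-[(1S,3S)-1,4-bis(benzyloxy)-3-methylbutyl]-2,2-dimethyl-1,3-dioxolane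
Conditions: NaH, BnBr, n-Bu4NI (cat.), THF/DMF, 0 °C to rt
Reagents that add atoms: benzyl bromide BrCc1ccccc1
Why: Williamson etherification of both hydroxyls gives benzyl ethers that tolerate strong base, aqueous acid and metathesis and can leave in the same flask as the later alkene hydrogenation.

Step 6
Reactants: 9 (4R)-4-[(1S,3S)-1,4-bis(benzyloxy)-3-methylbutyl]-2,2-dimethyl-1,3-dioxolane
Product: 10 (2R,3S,5S)-3,6-bis(benzyloxy)-5-methylhexane-1,2-diol
Conditions: AcOH/H2O (4:1), 45 °C
Reagents that add atoms: none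
Why: Acid-catalysed hydrolysis of the terminal acetonide should free the 1,2-diol without touching the benzyl ethers or any stereocentre.

Step 7
Reactants: 10 (2R,3S,5S)-3,6-bis(benzyloxy)-5-methylhexane-1,2-diol
Product: 12 (4R)-4-[(1S,3S)-1,4-bis(benzyloxy)-3-methylbutyl]-1,3,2-dioxathiolane 2,2-dioxide, via cyclic sulfite 11 (not isolated)
Conditions: SOCl2, Et3N, CH2Cl2, 0 °C; then RuCl3·xH2O (cat.), NaIO4, MeCN/CCl4/H2O, 0 °C
Reagents that add atoms: thionyl chloride O=S(Cl)Cl; sodium periodate [Na+].[O-]I(=O)(=O)=O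
Why: Standard two-stage cyclic sulfate synthesis (cyclic sulfite formation, then Ru-catalysed oxidation at sulfur) activates both C–O bonds of the diol with retention at C3.

Step 8
Reactants: 13 but-3-en-1-amine
Product: 14 N-(but-3-en-1-yl)acetamide
Conditions: Ac2O, Et3N, CH2Cl2, 0 °C to rt
Reagents that add atoms: acetic anhydride CC(=O)OC(C)=O
Why: Simple N-acylation of a primary amine, giving the secondary acetamide that supplies N4, C9a, C1 and the C5–C7 part of the chain with its metathesis handle.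

Step 9
Reactants: 14 N-(but-3-en-1-yl)acetamide; 12 (4R)-4-[(1S,3S)-1,4-bis(benzyloxy)-3-methylbutyl]-1,3,2-dioxathiolane 2,2-dioxide
Product: 17 (5S)-5-[(1S,3S)-1,4-bis(benzyloxy)-3-methylbutyl]-1-(but-3-en-1-yl)pyrrolidin-2-one, via dilithio dianion 15 (not isolated), via lithium amidate sulfate 16 (not isolated)
Conditions: 14, n-BuLi (2.1 equiv), THF, 0 °C; add 12, −78 to 0 °C; then DMPU, 50 °C
Reagents that add atoms: none
Why: Proposed new method: the carbon terminus of the N,C-dilithio dianion 15 should open the cyclic sulfate at its primary carbon (C1–C2 bond), and the lithium amidate left behind should then displace the secondary sulfate monoester in the same flask (N4–C3 bond), so that an acetamide and a diol-derived bis-electrophile are merged into the γ-lactam. The closest known reaction types are the C,N-cyclodialkylation of secondary amide dianions with 1,2-dielectrophiles such as epibromohydrin to 5-substituted pyrrolidin-2-ones and the double displacement of 1,2-cyclic sulfates by malonates or primary amines. The pyrrolidinone ring closes by a 5-exo-tet SN2 step. C3 is the only new stereocentre and is fixed by inversion of the (R)-configured, glyceraldehyde-derived sulfate carbon, which gives 3S with nitrogen syn to the C18 oxygen, while C18 and C20 are not touched. The step needs C- before N-alkylation, primary before secondary attack and N- rather than O-closure: the first follows from the higher nucleophilicity of the carbanion, the second from the steric bias of terminal cyclic sulfates, and the third is expected because an anionic amidate, as in the base-induced closure of 4-halobutanamides, alkylates on nitrogen when a five-membered lactam results. The monoalkyl sulfate anion formed in the first event is inert to intermolecular attack, which should prevent double alkylation, and the dibenzyl diol form of the future lactone tolerates the organolithium conditions.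

Step 10
Reactants: 17 (5S)-5-[(1S,3S)-1,4-bis(benzyloxy)-3-methylbutyl]-1-(but-3-en-1-yl)pyrrolidin-2-one; 18 (5S)-5-{[(1S,2R,5S)-5-methyl-2-(propan-2-yl)cyclohexyl]oxy}furan-2(5H)-one
Product: 21 (3S,5S)-5-[(1S,3S)-1,4-bis(benzyloxy)-3-methylbutyl]-1-(but-3-en-1-yl)-3-[(2S,3S,4S)-2-(d-menthyloxy)-4-methyl-5-oxooxolan-3-yl]pyrrolidin-2-one, via lactam lithium enolate 19 (not isolated), via lactone lithium enolate 20 (not isolated)
Conditions: LDA (1.05 equiv), THF, −78 °C; add 18, −78 °C; then MeI, DMPU, −78 to −20 °C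
Reagents that add atoms: iodomethane CI
Why: Tandem Michael addition–enolate alkylation on a 5-alkoxybutenolide: the lactam enolate should react on the face opposite the C3 side chain (C1 trans to C3), add to the butenolide face opposite the menthyloxy group (C12), and the lactone enolate so formed should be methylated anti to the new C12 substituent (C13).

Step 11
Reactants: 21 the menthyloxy lactone of step 10
Product: 22 (3S,5S)-5-[(1S,3S)-1,4-bis(benzyloxy)-3-methylbutyl]-1-(but-3-en-1-yl)-3-[(3S,4S)-2-hydroxy-4-methyl-5-oxooxolan-3-yl]pyrrolidin-2-one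
Conditions: TFA/H2O (9:1), 0 °C to rt
Reagents that add atoms: water O
Why: Acid hydrolysis of the pseudo-ester acetal should release the ring-chain tautomeric aldehyde acid and menthol without any base, so that C12 and C13 are not put at risk.

Step 12
Reactants: 22 the hydroxy lactone (pseudo-acid) of step 11
Product: 23 methyl (2S,3S)-3-{(3S,5S)-5-[(1S,3S)-1,4-bis(benzyloxy)-3-methylbutyl]-1-(but-3-en-1-yl)-2-oxopyrrolidin-3-yl}-2-methyl-4-oxobutanoate
Conditions: TMSCHN2, PhMe/MeOH (4:1), 0 °C; used without delay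
Reagents that add atoms: (trimethylsilyl)diazomethane C[Si](C)(C)C=[N+]=[N-]
Why: Esterification of the open carboxylic acid tautomer with the diazoalkane should pull the ring-chain equilibrium to the free C11 aldehyde as its methyl ester under neutral conditions.

Step 13
Reactants: 23 the aldehyde ester of step 12; 24 hex-1-en-3-one
Product: 27 (3S,5S)-5-[(1S,3S)-1,4-bis(benzyloxy)-3-methylbutyl]-1-(but-3-en-1-yl)-3-{(2R,3S,4S)-4-methyl-5-oxo-2-[(3S)-4-oxohex-5-en-3-yl]oxolan-3-yl}pyrrolidin-2-one, via boron enolate 25 (not isolated), via syn-aldol hydroxy ester 26 (not isolated)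
Conditions: 24, (−)-Ipc2BOTf, i-Pr2NEt, CH2Cl2, −78 °C; add 23, −78 to −20 °C; pH 7 buffer, MeOH, 30% H2O2, 0 °C; crude with PPTS (cat.), CH2Cl2, rt
Reagents that add atoms: none
Why: Chiral boron-enolate aldol reaction: enolisation can occur only at the propyl CH2 and should give the (Z)-enolate, which reacts through a closed Zimmerman–Traxler transition state to the 10,11-syn adduct with the Ipc ligands expected to direct attack to the si face of the aldehyde (10S,11R), after which the γ-hydroxy ester lactonises to the ring lactone with the C11 and C12 substituents cis.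

Step 14
Reactants: 27 the vinyl ketone lactone of step 13
Product: 28 (7E)-7,8-didehydro macrocyclic keto-lactam carrying the (1S,3S)-1,4-bis(benzyloxy)-3-methylbutyl chain on C3
Conditions: Hoveyda–Grubbs II (10 mol %), CH2Cl2 (1 mM), 40 °C
Reagents that add atoms: none
Why: Ring-closing metathesis between the N-butenyl terminus and the vinyl ketone should form C7=C8 with loss of ethene and close the 11-membered ring, enone-forming macrocyclic RCM with second-generation Ru carbenes being well precedented; the alkene geometry is of no consequence.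

Step 15
Reactants: 28 the macrocyclic enone of step 14
Product: 29 saturated macrocyclic keto-lactam carrying the (1S,3S)-1,4-dihydroxy-3-methylbutyl chain on C3
Conditions: H2 (1 atm), 10% Pd/C, EtOAc/EtOH, rt
Reagents that add atoms: none
Why: Pd-catalysed hydrogenation should saturate C7=C8 and hydrogenolyse both benzyl ethers in one operation while ketone, lactone and lactam stay untouched.

Step 16
Reactants: 29 the seco-diol of step 15
Product: 30 target CNP0147860.1
Conditions: TEMPO (20 mol %), PhI(OAc)2 (2.5 equiv), CH2Cl2, rt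
Reagents that add atoms: none
Why: TEMPO/PhI(OAc)2 oxidation is selective for the primary alcohol, whose aldehyde is trapped by the C18 hydroxyl as a lactol and oxidised on to the γ-lactone under non-basic conditions that spare the β-acyloxy ketone and the stereocentres at C10, C13 and C20.

**Compound list**

1 | 1,2:5,6-di-O-isopropylidene-D-mannitol | CC1(C)OC[C@@H](O1)[C@@H](O)[C@H](O)[C@H]1COC(C)(C)O1 | starting material
2 | (R)-2,2-dimethyl-1,3-dioxolane-4-carbaldehyde | CC1(C)OC[C@@H](O1)C=O | intermediate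
3 | ethyl 2-(bromomethyl)prop-2-enoate | C=C(CBr)C(=O)OCC | starting material
4 | [2-(ethoxycarbonyl)prop-2-en-1-yl]zinc bromide (formed in the flask) | C=C(C[Zn]Br)C(=O)OCC | intermediate
5 | ethyl (4S)-4-[(4R)-2,2-dimethyl-1,3-dioxolan-4-yl]-4-hydroxy-2-methylidenebutanoate, present as its zinc alkoxide (formed in the flask) | C=C(C[C@H](O)[C@H]1COC(C)(C)O1)C(=O)OCC | intermediate
6 | (5S)-5-[(4R)-2,2-dimethyl-1,3-dioxolan-4-yl]-3-methylideneoxolan-2-one | C=C1C[C@H](OC1=O)[C@H]1COC(C)(C)O1 | intermediate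
7 | (3S,5S)-5-[(4R)-2,2-dimethyl-1,3-dioxolan-4-yl]-3-methyloxolan-2-one | C[C@H]1C[C@H](OC1=O)[C@H]1COC(C)(C)O1 | intermediate
8 | (2S,4S)-4-[(4R)-2,2-dimethyl-1,3-dioxolan-4-yl]-2-methylbutane-1,4-diol | C[C@H](CO)C[C@H](O)[C@H]1COC(C)(C)O1 | intermediate
9 | (4R)-4-[(1S,3S)-1,4-bis(benzyloxy)-3-methylbutyl]-2,2-dimethyl-1,3-dioxolane | C[C@H](COCc1ccccc1)C[C@H](OCc1ccccc1)[C@H]1COC(C)(C)O1 | intermediate
10 | (2R,3S,5S)-3,6-bis(benzyloxy)-5-methylhexane-1,2-diol | C[C@H](COCc1ccccc1)C[C@H](OCc1ccccc1)[C@H](O)CO | intermediate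
11 | (4R)-4-[(1S,3S)-1,4-bis(benzyloxy)-3-methylbutyl]-1,3,2-dioxathiolane 2-oxide (cyclic sulfite, both S-epimers; formed in the flask) | C[C@H](COCc1ccccc1)C[C@H](OCc1ccccc1)[C@H]1COS(=O)O1 | intermediate
12 | (4R)-4-[(1S,3S)-1,4-bis(benzyloxy)-3-methylbutyl]-1,3,2-dioxathiolane 2,2-dioxide (cyclic sulfate) | C[C@H](COCc1ccccc1)C[C@H](OCc1ccccc1)[C@H]1COS(=O)(=O)O1 | intermediate
13 | but-3-en-1-amine | NCCC=C | starting material
14 | N-(but-3-en-1-yl)acetamide | CC(=O)NCCC=C | intermediate
15 | N,C-dilithio dianion of 14 (formed in the flask) | [Li+].[Li+].[CH2-]C(=O)[N-]CCC=C | intermediate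
16 | dilithium amidate/sulfate monoester of (4R,5S,7S)-5,8-bis(benzyloxy)-N-(but-3-en-1-yl)-7-methyl-4-(sulfooxy)octanamide (formed in the flask) | [Li+].[Li+].C=CCC[N-]C(=O)CC[C@@H](OS(=O)(=O)[O-])[C@@H](OCc1ccccc1)C[C@H](C)COCc1ccccc1 | intermediate
17 | (5S)-5-[(1S,3S)-1,4-bis(benzyloxy)-3-methylbutyl]-1-(but-3-en-1-yl)pyrrolidin-2-one | C=CCCN1C(=O)CC[C@H]1[C@@H](OCc1ccccc1)C[C@H](C)COCc1ccccc1 | intermediate
18 | (5S)-5-{[(1S,2R,5S)-5-methyl-2-(propan-2-yl)cyclohexyl]oxy}furan-2(5H)-one [(5S)-5-(d-menthyloxy)butenolide] | O=C1C=C[C@H](O1)O[C@H]1C[C@@H](C)CC[C@@H]1C(C)C | starting material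
19 | lithium enolate of lactam 17 (formed in the flask) | [Li+].C=CCCN1C([O-])=CC[C@H]1[C@@H](OCc1ccccc1)C[C@H](C)COCc1ccccc1 | intermediate
20 | lithium lactone enolate of the Michael adduct (formed in the flask) | [Li+].C=CCCN1C(=O)[C@@H](C[C@H]1[C@@H](OCc1ccccc1)C[C@H](C)COCc1ccccc1)[C@@H]1[C@@H](O[C@H]2C[C@@H](C)CC[C@@H]2C(C)C)OC([O-])=C1 | intermediate
21 | (3S,5S)-5-[(1S,3S)-1,4-bis(benzyloxy)-3-methylbutyl]-1-(but-3-en-1-yl)-3-[(2S,3S,4S)-2-(d-menthyloxy)-4-methyl-5-oxooxolan-3-yl]pyrrolidin-2-one | C=CCCN1C(=O)[C@@H](C[C@H]1[C@@H](OCc1ccccc1)C[C@H](C)COCc1ccccc1)[C@@H]1[C@@H](O[C@H]2C[C@@H](C)CC[C@@H]2C(C)C)OC(=O)[C@H]1C | intermediate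
22 | (3S,5S)-5-[(1S,3S)-1,4-bis(benzyloxy)-3-methylbutyl]-1-(but-3-en-1-yl)-3-[(3S,4S)-2-hydroxy-4-methyl-5-oxooxolan-3-yl]pyrrolidin-2-one (pseudo-acid, both C11 epimers, ring-chain tautomer of the aldehyde acid) | C=CCCN1C(=O)[C@@H](C[C@H]1[C@@H](OCc1ccccc1)C[C@H](C)COCc1ccccc1)[C@@H]1C(O)OC(=O)[C@H]1C | intermediate
23 | methyl (2S,3S)-3-{(3S,5S)-5-[(1S,3S)-1,4-bis(benzyloxy)-3-methylbutyl]-1-(but-3-en-1-yl)-2-oxopyrrolidin-3-yl}-2-methyl-4-oxobutanoate | C=CCCN1C(=O)[C@@H](C[C@H]1[C@@H](OCc1ccccc1)C[C@H](C)COCc1ccccc1)[C@H](C=O)[C@H](C)C(=O)OC | intermediate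
24 | hex-1-en-3-one | CCCC(=O)C=C | starting material
25 | (Z)-diisopinocampheylboron enolate of 24 (formed in the flask) | CC/C=C(\OB([C@@H]1C[C@@H]2C[C@H]([C@H]1C)C2(C)C)[C@@H]1C[C@@H]2C[C@H]([C@H]1C)C2(C)C)C=C | intermediate
26 | methyl (2S,3S,4R,5S)-3-{(3S,5S)-5-[(1S,3S)-1,4-bis(benzyloxy)-3-methylbutyl]-1-(but-3-en-1-yl)-2-oxopyrrolidin-3-yl}-5-ethyl-4-hydroxy-2-methyl-6-oxooct-7-enoate (formed in the flask) | C=CCCN1C(=O)[C@@H](C[C@H]1[C@@H](OCc1ccccc1)C[C@H](C)COCc1ccccc1)[C@H]([C@@H](O)[C@H](CC)C(=O)C=C)[C@H](C)C(=O)OC | intermediate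
27 | (3S,5S)-5-[(1S,3S)-1,4-bis(benzyloxy)-3-methylbutyl]-1-(but-3-en-1-yl)-3-{(2R,3S,4S)-4-methyl-5-oxo-2-[(3S)-4-oxohex-5-en-3-yl]oxolan-3-yl}pyrrolidin-2-one | C=CCCN1C(=O)[C@@H](C[C@H]1[C@@H](OCc1ccccc1)C[C@H](C)COCc1ccccc1)[C@@H]1[C@H]([C@H](CC)C(=O)C=C)OC(=O)[C@H]1C | intermediate
28 | (7E)-7,8-didehydro macrocyclic keto-lactam: the skeleton of 30 with C7=C8 and the pendant lactone opened as the (1S,3S)-1,4-bis(benzyloxy)-3-methylbutyl chain on C3 | CC[C@@H]1C(=O)/C=C/CCN2C(=O)[C@@H](C[C@H]2[C@@H](OCc3ccccc3)C[C@H](C)COCc3ccccc3)[C@@H]2[C@H]1OC(=O)[C@H]2C | intermediate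
29 | seco-diol: the skeleton of 30 with the pendant lactone opened as the (1S,3S)-1,4-dihydroxy-3-methylbutyl chain on C3 | CC[C@@H]1C(=O)CCCCN2C(=O)[C@@H](C[C@H]2[C@@H](O)C[C@H](C)CO)[C@@H]2[C@H]1OC(=O)[C@H]2C | intermediate
30 | target CNP0147860.1 (tuberostemonone-type 9,9a-seco keto-lactam; 1S,3S,10S,11R,12S,13S,18S,20S) | CC[C@@H]1C(=O)CCCCN2C(=O)[C@@H](C[C@H]2[C@@H]2C[C@H](C)C(=O)O2)[C@@H]2[C@H]1OC(=O)[C@H]2C | target

**Count and risks**

Total steps: 16. Longest linear sequence: 15 steps (steps 1–7 and 9–16; step 8 is a one-step branch).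

Steps most likely to fail:

1. Step 9 (proposed new method). The lithium amidate may close through oxygen to a cyclic imidate that is lost on work-up, or may eliminate the hindered, β-oxygenated secondary sulfate instead of displacing it. The fallback uses only known reactions and sets out from diol 10 and amide 14. Selective sulfonylation of the primary hydroxyl (TsCl, cat. Bu2SnO, Et3N) would give (2R,3S,5S)-3,6-bis(benzyloxy)-2-hydroxy-5-methylhexyl 4-methylbenzenesulfonate F1, and K2CO3 in MeOH would close it to (2R)-2-[(1S,3S)-1,4-bis(benzyloxy)-3-methylbutyl]oxirane F2 with C3 unchanged. Opening of F2 at its terminal carbon by the dianion of 14 (n-BuLi, THF) is a known amide-dianion alkylation and should give (4R,5S,7S)-5,8-bis(benzyloxy)-N-(but-3-en-1-yl)-4-hydroxy-7-methyloctanamide F3. MsCl/Et3N would convert it into the 4-O-methanesulfonate of that hydroxy amide F4, and KOt-Bu in THF should close the lactam by N-alkylation with inversion at C3, which returns to 17.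

2. Step 13. Reagent control by the boron ligands has to override the facial bias of the α-branched aldehyde, and the enone-derived enolate may polymerise or react by conjugate addition. The fallback sets out from aldehyde ester 23. An Evans syn-aldol reaction with (S)-4-benzyl-3-butanoyloxazolidin-2-one (Bu2BOTf, i-Pr2NEt, CH2Cl2), whose sense for 10S,11R is secure, would give the open-chain Evans aldol imide hydroxy ester F5. PPTS would lactonise it to the ring-lactone acyl oxazolidinone F6. LiOH/H2O2 would remove the auxiliary to give the ring-lactone carboxylic acid F7 (relactonised on acidification if the lactone opens). Oxalyl chloride with cat. DMF would give the acid chloride F8, and a Stille acylation with tributyl(vinyl)stannane and a Pd(0) catalyst would deliver the vinyl ketone and rejoin the route at 27.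

3. Step 14. Intermolecular metathesis (oligomerisation) may outrun closure of the bridged 11-membered ring, which is already constrained by the cis-substituted ring lactone. The fallback sets out from hydroxy ester 26, isolated before the PPTS treatment. Ring-closing metathesis on this seco-lactone, where the chain is not yet pinned by the lactone, would give the macrocyclic enone hydroxy ester F9, and PPTS-catalysed lactonisation would then return to 28.

Further compounds
F1 | step 9 | (2R,3S,5S)-3,6-bis(benzyloxy)-2-hydroxy-5-methylhexyl 4-methylbenzenesulfonate | C[C@H](COCc1ccccc1)C[C@H](OCc1ccccc1)[C@H](O)COS(=O)(=O)c1ccc(C)cc1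
F2 | step 9 | (2R)-2-[(1S,3S)-1,4-bis(benzyloxy)-3-methylbutyl]oxirane | C[C@H](COCc1ccccc1)C[C@H](OCc1ccccc1)[C@H]1CO1
F3 | step 9 | (4R,5S,7S)-5,8-bis(benzyloxy)-N-(but-3-en-1-yl)-4-hydroxy-7-methyloctanamide | C=CCCNC(=O)CC[C@@H](O)[C@@H](OCc1ccccc1)C[C@H](C)COCc1ccccc1
F4 | step 9 | 4-O-methanesulfonate of the hydroxy amide F3 | C=CCCNC(=O)CC[C@@H](OS(C)(=O)=O)[C@@H](OCc1ccccc1)C[C@H](C)COCc1ccccc1
F5 | step 13 | open-chain Evans aldol imide hydroxy ester | C=CCCN1C(=O)[C@@H](C[C@H]1[C@@H](OCc1ccccc1)C[C@H](C)COCc1ccccc1)[C@H]([C@@H](O)[C@H](CC)C(=O)N1[C@@H](Cc2ccccc2)COC1=O)[C@H](C)C(=O)OC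
F6 | step 13 | ring-lactone acyl oxazolidinone | C=CCCN1C(=O)[C@@H](C[C@H]1[C@@H](OCc1ccccc1)C[C@H](C)COCc1ccccc1)[C@@H]1[C@H]([C@H](CC)C(=O)N2[C@@H](Cc3ccccc3)COC2=O)OC(=O)[C@H]1C
F7 | step 13 | ring-lactone carboxylic acid | C=CCCN1C(=O)[C@@H](C[C@H]1[C@@H](OCc1ccccc1)C[C@H](C)COCc1ccccc1)[C@@H]1[C@H]([C@H](CC)C(O)=O)OC(=O)[C@H]1C
F8 | step 13 | ring-lactone acid chloride | C=CCCN1C(=O)[C@@H](C[C@H]1[C@@H](OCc1ccccc1)C[C@H](C)COCc1ccccc1)[C@@H]1[C@H]([C@H](CC)C(Cl)=O)OC(=O)[C@H]1C
F9 | step 14 | macrocyclic enone hydroxy ester (seco-lactone) | CC[C@@H]1C(=O)/C=C/CCN2C(=O)[C@@H](C[C@H]2[C@@H](OCc3ccccc3)C[C@H](C)COCc3ccccc3)[C@@H]([C@H](C)C(=O)OC)[C@H]1O
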